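**Retrosynthetic overview**

1. Target 25 ⇐ C3 desilylation and C8 angeloylation ⇐ 8-hydroxy-10-acetate 21 ⇐ Evans–Tishchenko (C8 reduction and C10 acetylation together) ⇐ tertiary aldol 19 ⇐ N–O cleavage of bridged isoxazoline 17.
2. Key step: 17 ⇐ nitro enone 15 by intramolecular nitrile oxide–alkene cycloaddition; C8–C9 and O–C10 form together, closing the ten-membered carbocycle and the isoxazoline in one operation and creating C10.
3. 15 ⇐ Mukaiyama aldol (C2–C3) of aldehyde 11 with the silyl dienol ether of 3-methylbut-3-en-2-one; 11 ⇐ SN2′ addition of nitromethane (C7–C8) to bromomethyl butenolide 8.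
4. 8 ⇐ allylic bromination of methylene lactone 7 ⇐ catalytic asymmetric 2-(ethoxycarbonyl)allylation/lactonisation of Roche-derived aldehyde 4.
5. Ring order: lactone (step 3); carbocycle and isoxazoline together (step 11); the isoxazoline is then opened to the 8,10-dioxygenation.

Assumption 1: locants C1–C15 are the germacrane locants of the target (C1 ring ketone, C3 carbinol, C4/C15, C6 lactone O–CH, C7, C8 acyloxy CH, C9, C10/C14, C11–C13 lactone carbons); the CIP letter of C7 changes along the route only because neighbour priorities change.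
Assumption 2: in step 3 the ligand enantiomer is the one that delivers the 6R carbinol (catalyst control).

**Route**

Step 1
Reactants: 1 (R)-3-bromo-2-methylpropan-1-ol
Product: 2 (R)-(3-bromo-2-methylpropoxy)(tert-butyl)dimethylsilane
Conditions: TBSCl, imidazole, CH2Cl2, 0 °C to rt
Reagents that add atoms: tert-butyldimethylsilyl chloride, CC(C)(C)[Si](C)(C)Cl
Why: O-silylation of the primary alcohol; the chiral-pool stereocentre (C4 of the target) is not touched.

Step 2
Reactants: 2 (R)-(3-bromo-2-methylpropoxy)(tert-butyl)dimethylsilane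
Product: 4 (S)-4-[(tert-butyldimethylsilyl)oxy]-3-methylbutanal, via Grignard reagent 3 (not isolated)
Conditions: Mg, THF, reflux; DMF, 0 °C; aq. NH4Cl
Reagents that add atoms: N,N-dimethylformamide, CN(C)C=O
Why: Bouveault formylation of a primary Grignard reagent; the stereocentre is β to magnesium and configurationally stable.

Step 3
Reactants: 4 (S)-4-[(tert-butyldimethylsilyl)oxy]-3-methylbutanal; 5 ethyl 2-(bromomethyl)acrylate
Product: 7 (5R)-5-{(2S)-3-[(tert-butyldimethylsilyl)oxy]-2-methylpropyl}-3-methylidenedihydrofuran-2(3H)-one, via hydroxy ester 6 (not isolated)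
Conditions: CrCl2 (10 mol %), chiral 3,6-di-tert-butyl-1,8-bis(4-isopropyl-4,5-dihydrooxazol-2-yl)carbazole ligand (12 mol %), Mn powder, TMSCl, Et3N (0.3 equiv), THF, rt; then PPTS, wet CH2Cl2, 40 °C
Reagents that add atoms: none
Why: Catalytic asymmetric Nozaki–Hiyama–Kishi-type 2-(alkoxycarbonyl)allylation, in which the chiral divalent-chromium complex selects the aldehyde face (C6 = R, catalyst control over the remote C4 centre), followed by acid-promoted lactonisation of the γ-hydroxy ester.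

Step 4
Reactants: 7 (5R)-5-{(2S)-3-[(tert-butyldimethylsilyl)oxy]-2-methylpropyl}-3-methylidenedihydrofuran-2(3H)-one
Product: 8 (5R)-3-(bromomethyl)-5-{(2S)-3-[(tert-butyldimethylsilyl)oxy]-2-methylpropyl}furan-2(5H)-one
Conditions: NBS (1.05 equiv), AIBN (5 mol %), PhCF3, 80 °C
Reagents that add atoms: N-bromosuccinimide, O=C1CCC(=O)N1Br
Why: Wohl–Ziegler bromination with allylic transposition; the only allylic C–H bonds of 7 are at C7, and the allyl radical is brominated at the exocyclic terminus to give the conjugated butenolide without touching C6.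

Step 5
Reactants: 8 (5R)-3-(bromomethyl)-5-{(2S)-3-[(tert-butyldimethylsilyl)oxy]-2-methylpropyl}furan-2(5H)-one
Product: 9 (4R,5R)-5-{(2S)-3-[(tert-butyldimethylsilyl)oxy]-2-methylpropyl}-3-methylidene-4-(nitromethyl)dihydrofuran-2(3H)-one
Conditions: MeNO2 (20 equiv), DBU (1.1 equiv), MeCN, −20 °C
Reagents that add atoms: nitromethane, C[N+](=O)[O-]
Why: SN2′ substitution (Michael addition of the nitronate at C7, then E1cB loss of bromide) restores the exo-methylene; the nucleophile enters anti to the C6 side chain, so C7 is set trans to C6 as in the target's lactone fusion.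

Step 6
Reactants: 9 (4R,5R)-5-{(2S)-3-[(tert-butyldimethylsilyl)oxy]-2-methylpropyl}-3-methylidene-4-(nitromethyl)dihydrofuran-2(3H)-one
Product: 10 (4R,5R)-5-[(2S)-3-hydroxy-2-methylpropyl]-3-methylidene-4-(nitromethyl)dihydrofuran-2(3H)-one
Conditions: HF·pyridine, THF, 0 °C to rt
Reagents that add atoms: none
Why: Acidic fluoride desilylation; base is avoided because of the nitroalkane and the Michael acceptor.

Step 7
Reactants: 10 (4R,5R)-5-[(2S)-3-hydroxy-2-methylpropyl]-3-methylidene-4-(nitromethyl)dihydrofuran-2(3H)-one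
Product: 11 (2S)-2-methyl-3-[(2R,3R)-4-methylidene-3-(nitromethyl)-5-oxotetrahydrofuran-2-yl]propanal
Conditions: TEMPO (10 mol %), PhI(OAc)2 (1.1 equiv), CH2Cl2, rt; used crude
Reagents that add atoms: none
Why: Oxoammonium (TEMPO/PhI(OAc)2) oxidation under slightly acidic, base-free conditions, which avoids epimerisation at C4 and the six-membered intramolecular Henry reaction.

Step 8
Reactants: 12 3-methylbut-3-en-2-one
Product: 13 trimethyl[(3-methylbuta-1,3-dien-2-yl)oxy]silane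
Conditions: LiN(iPr)2, THF, −78 °C; TMSCl
Reagents that add atoms: chlorotrimethylsilane, C[Si](C)(C)Cl
Why: Kinetic enolisation at the only enolisable position (the methyl group) and O-silylation.

Step 9
Reactants: 11 (2S)-2-methyl-3-[(2R,3R)-4-methylidene-3-(nitromethyl)-5-oxotetrahydrofuran-2-yl]propanal; 13 trimethyl[(3-methylbuta-1,3-dien-2-yl)oxy]silane
Product: 14 (4R,5R)-5-[(2S,3S)-3-hydroxy-2,6-dimethyl-5-oxohept-6-en-1-yl]-3-methylidene-4-(nitromethyl)dihydrofuran-2(3H)-one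
Conditions: BF3·OEt2 (1.1 equiv), CH2Cl2, −78 °C; pH 7 buffer
Reagents that add atoms: none
Why: Mukaiyama aldol through an open transition state; Felkin–Anh attack on the α-methyl aldehyde (CH2–lactone arm as the large group) sets C3 as S (3,4-syn), and a diastereomer ratio of roughly 5:1 is expected, with separation at this stage.

Step 10
Reactants: 14 (4R,5R)-5-[(2S,3S)-3-hydroxy-2,6-dimethyl-5-oxohept-6-en-1-yl]-3-methylidene-4-(nitromethyl)dihydrofuran-2(3H)-one
Product: 15 (4R,5R)-5-{(2S,3S)-2,6-dimethyl-5-oxo-3-[(triethylsilyl)oxy]hept-6-en-1-yl}-3-methylidene-4-(nitromethyl)dihydrofuran-2(3H)-one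
Conditions: TESCl, imidazole, DMF, 0 °C
Reagents that add atoms: chlorotriethylsilane, CC[Si](Cl)(CC)CC
Why: Silylation blocks the C3 hydroxyl (needed for steps 11, 13 and 14) and stops oxa-Michael closure onto the enone.

Step 11
Reactants: 15 (4R,5R)-5-{(2S,3S)-2,6-dimethyl-5-oxo-3-[(triethylsilyl)oxy]hept-6-en-1-yl}-3-methylidene-4-(nitromethyl)dihydrofuran-2(3H)-one
Product: 17 (3S,4S,6R,7R,10R)-8,10-(nitrilooxy)-1-oxo-3-[(triethylsilyl)oxy]germacr-11(13)-en-12,6-olide (bridged 2-isoxazoline C8=N–O–C10), via nitrile oxide 16 (not isolated)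
Conditions: PhNCO (4 equiv), Et3N (0.3 equiv), toluene, 40 °C, syringe-pump addition of 15 over 12 h (final 2 mM)
Reagents that add atoms: none
Why: Mukaiyama dehydration of the primary nitro group gives the nitrile oxide, which adds intramolecularly to the 1,1-disubstituted enone with the normal regiochemistry (carbon to the CH2 terminus, oxygen to the methyl- and acyl-bearing carbon), closing the ten-membered carbocycle and the isoxazoline together; the methylene lactone cannot compete intramolecularly (three- or four-membered ring), and C10 (R) is set by the macrocyclic transition state, expected to close on the ring face next to C7–H and away from the lactone arm, though this facial preference is not established.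

Step 12
Reactants: 17 (3S,4S,6R,7R,10R)-8,10-(nitrilooxy)-1-oxo-3-[(triethylsilyl)oxy]germacr-11(13)-en-12,6-olide
Product: 19 (3S,4S,6R,7S,10R)-10-hydroxy-1,8-dioxo-3-[(triethylsilyl)oxy]germacr-11(13)-en-12,6-olide, via hydroxy imine 18 (not isolated)
Conditions: Mo(CO)6 (1 equiv), MeCN/H2O 15:1, 80 °C, short reaction time
Reagents that add atoms: water, O
Why: Zerovalent molybdenum cleaves the N–O bond reductively and the β-hydroxy imine hydrolyses to the C8 ketone; alkenes, esters and the silyl ether are inert and no stereocentre is formed.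

Step 13
Reactants: 19 (3S,4S,6R,7S,10R)-10-hydroxy-1,8-dioxo-3-[(triethylsilyl)oxy]germacr-11(13)-en-12,6-olide
Product: 21 (3S,4S,6R,7R,8R,10R)-10-acetoxy-8-hydroxy-1-oxo-3-[(triethylsilyl)oxy]germacr-11(13)-en-12,6-olide, via hemiacetal 20 (not isolated)
Conditions: SmI2 (30 mol %, premixed with CH3CHO), CH3CHO (10 equiv), THF, −10 °C
Reagents that add atoms: acetaldehyde, CC=O
Why: Evans–Tishchenko reduction: trivalent samarium holds the C10-alkoxide/acetaldehyde hemiacetal and the C8 ketone in a six-membered chair, hydride is delivered intramolecularly to C8 (8R, 1,3-anti to the C10 oxygen) and the hemiacetal becomes the C10 acetate; the C1 ketone (five-membered transition state, neopentyl) and the silylated C3 oxygen cannot take part.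

Step 14
Reactants: 21 (3S,4S,6R,7R,8R,10R)-10-acetoxy-8-hydroxy-1-oxo-3-[(triethylsilyl)oxy]germacr-11(13)-en-12,6-olide; 22 angelic acid [(2Z)-2-methylbut-2-enoic acid]
Product: 24 (3S,4S,6R,7S,8R,10R)-10-acetoxy-8-[(2Z)-2-methylbut-2-enoyloxy]-1-oxo-3-[(triethylsilyl)oxy]germacr-11(13)-en-12,6-olide, via mixed anhydride 23 (not isolated)
Conditions: 22 (3 equiv), 2,4,6-trichlorobenzoyl chloride (3 equiv), Et3N, toluene, rt; then 21, 80 °C, no DMAP
Reagents that add atoms: none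
Why: Yamaguchi esterification through the mixed anhydride, which acylates the hindered secondary alcohol with retention and, without DMAP, keeps the Z (angelate) geometry.

Step 15
Reactants: 24 (3S,4S,6R,7S,8R,10R)-10-acetoxy-8-[(2Z)-2-methylbut-2-enoyloxy]-1-oxo-3-[(triethylsilyl)oxy]germacr-11(13)-en-12,6-olide
Product: 25 (3aS,4R,6R,9S,10S,11aR)-6-acetoxy-9-hydroxy-6,10-dimethyl-3-methylidene-2,7-dioxododecahydrocyclodeca[b]furan-4-yl (2Z)-2-methylbut-2-enoate (target)
Conditions: HF·pyridine, pyridine/THF, 0 °C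
Reagents that add atoms: none
Why: Mild acidic desilylation frees the C3 hydroxyl without retro-aldol, acyl migration or angelate isomerisation.

**Compound list**

1 | (R)-3-bromo-2-methylpropan-1-ol | BrC[C@H](C)CO | starting material
2 | (R)-(3-bromo-2-methylpropoxy)(tert-butyl)dimethylsilane | BrC[C@H](C)CO[Si](C)(C)C(C)(C)C | intermediate
3 | (R)-{3-[(tert-butyldimethylsilyl)oxy]-2-methylpropyl}magnesium bromide | Br[Mg]C[C@H](C)CO[Si](C)(C)C(C)(C)C | intermediate
4 | (S)-4-[(tert-butyldimethylsilyl)oxy]-3-methylbutanal | O=CC[C@H](C)CO[Si](C)(C)C(C)(C)C | intermediate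
5 | ethyl 2-(bromomethyl)acrylate | C=C(CBr)C(=O)OCC | starting material
6 | ethyl (4R,6S)-7-[(tert-butyldimethylsilyl)oxy]-4-hydroxy-6-methyl-2-methylideneheptanoate | C=C(C[C@H](O)C[C@H](C)CO[Si](C)(C)C(C)(C)C)C(=O)OCC | intermediate
7 | (5R)-5-{(2S)-3-[(tert-butyldimethylsilyl)oxy]-2-methylpropyl}-3-methylidenedihydrofuran-2(3H)-one | C=C1C(=O)O[C@H](C[C@H](C)CO[Si](C)(C)C(C)(C)C)C1 | intermediate
8 | (5R)-3-(bromomethyl)-5-{(2S)-3-[(tert-butyldimethylsilyl)oxy]-2-methylpropyl}furan-2(5H)-one | O=C1O[C@H](C[C@H](C)CO[Si](C)(C)C(C)(C)C)C=C1CBr | intermediate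
9 | (4R,5R)-5-{(2S)-3-[(tert-butyldimethylsilyl)oxy]-2-methylpropyl}-3-methylidene-4-(nitromethyl)dihydrofuran-2(3H)-one | C=C1C(=O)O[C@H](C[C@H](C)CO[Si](C)(C)C(C)(C)C)[C@H]1C[N+](=O)[O-] | intermediate
10 | (4R,5R)-5-[(2S)-3-hydroxy-2-methylpropyl]-3-methylidene-4-(nitromethyl)dihydrofuran-2(3H)-one | C=C1C(=O)O[C@H](C[C@H](C)CO)[C@H]1C[N+](=O)[O-] | intermediate
11 | (2S)-2-methyl-3-[(2R,3R)-4-methylidene-3-(nitromethyl)-5-oxotetrahydrofuran-2-yl]propanal | C=C1C(=O)O[C@H](C[C@H](C)C=O)[C@H]1C[N+](=O)[O-] | intermediate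
12 | 3-methylbut-3-en-2-one | CC(=O)C(C)=C | starting material
13 | trimethyl[(3-methylbuta-1,3-dien-2-yl)oxy]silane | C=C(C)C(=C)O[Si](C)(C)C | intermediate
14 | (4R,5R)-5-[(2S,3S)-3-hydroxy-2,6-dimethyl-5-oxohept-6-en-1-yl]-3-methylidene-4-(nitromethyl)dihydrofuran-2(3H)-one | C=C1C(=O)O[C@H](C[C@H](C)[C@@H](O)CC(=O)C(C)=C)[C@H]1C[N+](=O)[O-] | intermediate
15 | (4R,5R)-5-{(2S,3S)-2,6-dimethyl-5-oxo-3-[(triethylsilyl)oxy]hept-6-en-1-yl}-3-methylidene-4-(nitromethyl)dihydrofuran-2(3H)-one | C=C1C(=O)O[C@H](C[C@H](C)[C@@H](O[Si](CC)(CC)CC)CC(=O)C(C)=C)[C@H]1C[N+](=O)[O-] | intermediate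
16 | (2R,3R)-2-{(2S,3S)-2,6-dimethyl-5-oxo-3-[(triethylsilyl)oxy]hept-6-en-1-yl}-4-methylidene-5-oxotetrahydrofuran-3-carbonitrile oxide | C=C1C(=O)O[C@H](C[C@H](C)[C@@H](O[Si](CC)(CC)CC)CC(=O)C(C)=C)[C@H]1C#[N+][O-] | intermediate
17 | (3S,4S,6R,7R,10R)-8,10-(nitrilooxy)-1-oxo-3-[(triethylsilyl)oxy]germacr-11(13)-en-12,6-olide (ten-membered carbocycle bridged by a 2-isoxazoline, C8=N–O–C10, C9 = isoxazoline CH2) | C=C1C(=O)O[C@@H]2C[C@H](C)[C@@H](O[Si](CC)(CC)CC)CC(=O)[C@]3(C)ON=C(C3)[C@@H]12 | intermediate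
18 | (3S,4S,6R,7R,10R)-10-hydroxy-8-imino-1-oxo-3-[(triethylsilyl)oxy]germacr-11(13)-en-12,6-olide | C=C1C(=O)O[C@@H]2C[C@H](C)[C@@H](O[Si](CC)(CC)CC)CC(=O)[C@](C)(O)CC(=N)[C@@H]12 | intermediate
19 | (3S,4S,6R,7S,10R)-10-hydroxy-1,8-dioxo-3-[(triethylsilyl)oxy]germacr-11(13)-en-12,6-olide | C=C1C(=O)O[C@@H]2C[C@H](C)[C@@H](O[Si](CC)(CC)CC)CC(=O)[C@](C)(O)CC(=O)[C@@H]12 | intermediate
20 | (3S,4S,6R,7S,10R)-10-(1-hydroxyethoxy)-1,8-dioxo-3-[(triethylsilyl)oxy]germacr-11(13)-en-12,6-olide (samarium-bound hemiacetal, hemiacetal carbon undefined) | C=C1C(=O)O[C@@H]2C[C@H](C)[C@@H](O[Si](CC)(CC)CC)CC(=O)[C@](C)(OC(C)O)CC(=O)[C@@H]12 | intermediate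
21 | (3S,4S,6R,7R,8R,10R)-10-acetoxy-8-hydroxy-1-oxo-3-[(triethylsilyl)oxy]germacr-11(13)-en-12,6-olide | C=C1C(=O)O[C@@H]2C[C@H](C)[C@@H](O[Si](CC)(CC)CC)CC(=O)[C@](C)(OC(C)=O)C[C@@H](O)[C@@H]12 | intermediate
22 | angelic acid, (2Z)-2-methylbut-2-enoic acid | C/C=C(/C)C(=O)O | starting material
23 | (2Z)-2-methylbut-2-enoic 2,4,6-trichlorobenzoic anhydride | C/C=C(/C)C(=O)OC(=O)c1c(Cl)cc(Cl)cc1Cl | intermediate
24 | (3S,4S,6R,7S,8R,10R)-10-acetoxy-8-[(2Z)-2-methylbut-2-enoyloxy]-1-oxo-3-[(triethylsilyl)oxy]germacr-11(13)-en-12,6-olide | C=C1C(=O)O[C@@H]2C[C@H](C)[C@@H](O[Si](CC)(CC)CC)CC(=O)[C@](C)(OC(C)=O)C[C@@H](OC(=O)/C(C)=C\C)[C@@H]12 | intermediate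
25 | (3aS,4R,6R,9S,10S,11aR)-6-acetoxy-9-hydroxy-6,10-dimethyl-3-methylidene-2,7-dioxododecahydrocyclodeca[b]furan-4-yl (2Z)-2-methylbut-2-enoate | C=C1C(=O)O[C@@H]2C[C@H](C)[C@@H](O)CC(=O)[C@](C)(OC(C)=O)C[C@@H](OC(=O)/C(C)=C\C)[C@@H]12 | target

**Step count**

Total: 15 steps. Longest linear sequence: 14 steps (1 → 25 through steps 1–7 and 9–15); step 8 is a one-step side branch.

**Steps most likely to fail, with fallbacks**

Step 11 (macrocyclic nitrile oxide cycloaddition). The ten-membered ring is at the lower size limit for the bridged mode, so dimers or oligomers may dominate, and the C10 face is decided only by the macrocyclic transition state. Fallback: make the two bonds in the opposite order and close the ring at C2–C3. Setting out from 9, Mukaiyama dehydration (PhNCO, Et3N) in the presence of excess 12 gives (4R,5R)-4-[(5R)-5-acetyl-5-methyl-4,5-dihydroisoxazol-3-yl]-5-{(2S)-3-[(tert-butyldimethylsilyl)oxy]-2-methylpropyl}-3-methylidenedihydrofuran-2(3H)-one F1, whose C10 epimers are separated. HF·pyridine gives the primary alcohol (4R,5R)-4-[(5R)-5-acetyl-5-methyl-4,5-dihydroisoxazol-3-yl]-5-[(2S)-3-hydroxy-2-methylpropyl]-3-methylidenedihydrofuran-2(3H)-one F2. TEMPO/PhI(OAc)2 gives the keto aldehyde (2S)-3-{(2R,3R)-3-[(5R)-5-acetyl-5-methyl-4,5-dihydroisoxazol-3-yl]-4-methylidene-5-oxotetrahydrofuran-2-yl}-2-methylpropanal F3. An intramolecular aldol of the methyl ketone onto the aldehyde (LiN(SiMe3)2, THF, −78 °C, 1 mM) closes the carbocycle to (3S,4S,6R,7R,10R)-3-hydroxy-8,10-(nitrilooxy)-1-oxogermacr-11(13)-en-12,6-olide F4. TESCl/imidazole then returns to the route at 17.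

Step 12 (N–O cleavage). Product 19 is a β-acyl α-methylene lactone and a tertiary aldol, so in hot aqueous MeCN C7 may epimerise, the alkene may move into conjugation, or the ring may open by retro-aldol. Fallback: mask the methylene lactone and cleave the N–O bond by hydrogenolysis at room temperature. Setting out from 17, Me2NH (THF) gives the conjugate adduct (3S,4S,6R,7R,10R)-13-(dimethylamino)-8,10-(nitrilooxy)-1-oxo-3-[(triethylsilyl)oxy]germacran-12,6-olide F5 (C11 epimers, inconsequential). H2, Raney Ni and B(OH)3 in MeOH/H2O give (3S,4S,6R,7S,10R)-13-(dimethylamino)-10-hydroxy-1,8-dioxo-3-[(triethylsilyl)oxy]germacran-12,6-olide F6. MeI followed by aq. NaHCO3 eliminates the amine and returns to the route at 19.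

Step 13 (Evans–Tishchenko on a tertiary carbinol). Hemiacetal formation at the hindered C10 alkoxide may be slow, and retro-aldol or reduction of the C1 ketone may compete. Fallback: external hydride, then inversion and separate acylations. Setting out from 19, Narasaka–Prasad reduction (Et2BOMe, NaBH4, THF/MeOH, −78 °C; only C8 sits in a six-membered boron chelate) gives the 1,3-syn diol (3S,4S,6R,7R,8S,10R)-8,10-dihydroxy-1-oxo-3-[(triethylsilyl)oxy]germacr-11(13)-en-12,6-olide F7. Mitsunobu esterification with 22 (PPh3, DIAD, toluene, 0 °C) inverts C8 and gives (3S,4S,6R,7S,8R,10R)-10-hydroxy-8-[(2Z)-2-methylbut-2-enoyloxy]-1-oxo-3-[(triethylsilyl)oxy]germacr-11(13)-en-12,6-olide F8. Acetylation of the tertiary hydroxyl (Ac2O, DMAP, Et3N, 40 °C) returns to the route at 24.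

**Further compounds**

F1 | step 11 | (4R,5R)-4-[(5R)-5-acetyl-5-methyl-4,5-dihydroisoxazol-3-yl]-5-{(2S)-3-[(tert-butyldimethylsilyl)oxy]-2-methylpropyl}-3-methylidenedihydrofuran-2(3H)-one | C=C1C(=O)O[C@H](C[C@H](C)CO[Si](C)(C)C(C)(C)C)[C@H]1C2=NO[C@@](C)(C(C)=O)C2
F2 | step 11 | (4R,5R)-4-[(5R)-5-acetyl-5-methyl-4,5-dihydroisoxazol-3-yl]-5-[(2S)-3-hydroxy-2-methylpropyl]-3-methylidenedihydrofuran-2(3H)-one | C=C1C(=O)O[C@H](C[C@H](C)CO)[C@H]1C2=NO[C@@](C)(C(C)=O)C2
F3 | step 11 | (2S)-3-{(2R,3R)-3-[(5R)-5-acetyl-5-methyl-4,5-dihydroisoxazol-3-yl]-4-methylidene-5-oxotetrahydrofuran-2-yl}-2-methylpropanal | C=C1C(=O)O[C@H](C[C@H](C)C=O)[C@H]1C2=NO[C@@](C)(C(C)=O)C2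
F4 | step 11 | (3S,4S,6R,7R,10R)-3-hydroxy-8,10-(nitrilooxy)-1-oxogermacr-11(13)-en-12,6-olide | C=C1C(=O)O[C@@H]2C[C@H](C)[C@@H](O)CC(=O)[C@]3(C)ON=C(C3)[C@@H]12
F5 | step 12 | (3S,4S,6R,7R,10R)-13-(dimethylamino)-8,10-(nitrilooxy)-1-oxo-3-[(triethylsilyl)oxy]germacran-12,6-olide | CN(C)CC1C(=O)O[C@@H]2C[C@H](C)[C@@H](O[Si](CC)(CC)CC)CC(=O)[C@]3(C)ON=C(C3)[C@@H]12
F6 | step 12 | (3S,4S,6R,7S,10R)-13-(dimethylamino)-10-hydroxy-1,8-dioxo-3-[(triethylsilyl)oxy]germacran-12,6-olide | CN(C)CC1C(=O)O[C@@H]2C[C@H](C)[C@@H](O[Si](CC)(CC)CC)CC(=O)[C@](C)(O)CC(=O)[C@@H]12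
F7 | step 13 | (3S,4S,6R,7R,8S,10R)-8,10-dihydroxy-1-oxo-3-[(triethylsilyl)oxy]germacr-11(13)-en-12,6-olide | C=C1C(=O)O[C@@H]2C[C@H](C)[C@@H](O[Si](CC)(CC)CC)CC(=O)[C@](C)(O)C[C@H](O)[C@@H]12
F8 | step 13 | (3S,4S,6R,7S,8R,10R)-10-hydroxy-8-[(2Z)-2-methylbut-2-enoyloxy]-1-oxo-3-[(triethylsilyl)oxy]germacr-11(13)-en-12,6-olide | C=C1C(=O)O[C@@H]2C[C@H](C)[C@@H](O[Si](CC)(CC)CC)CC(=O)[C@](C)(O)C[C@@H](OC(=O)/C(C)=C\C)[C@@H]12
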